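The target is disconnected across ring A: breaking C8–C8a and C4a–C5 turns C5–C8, whose C5 and C7 carry the phloroglucinol oxygens, into an acetoacetate-derived 1,3-bis(silyloxy)diene and leaves C4a=C8a as the enone double bond of a monocyclic ring C. The key step joins the two in one operation: conjugate addition of the diene at C8a, loss of HBr and methanol, and Claisen closure aromatise ring A while C2, set earlier by a catalytic asymmetric hetero-Diels–Alder reaction, looks on. Its precursor is the (2S)-5-bromo-2-aryl-2,3-dihydropyran-4-one that already holds ring B with its prenyl group and a silyl-protected phenol.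

Key step: step 7

Remark: flavanone numbering (O1, C2, C3, C4, C4a, C5–C8, C8a; ring A benzo, ring B aryl, ring C pyranone) is used for the precursors as well; Ar = 3-methoxy-5-(3-methylbut-2-en-1-yl)-4-(triisopropylsilyloxy)phenyl.

Remark: the ring B phenol is carried as a triisopropylsilyl ether, because an acetal-type group would be ionised by the silyl triflate of the key step and would alkylate the diene, and because the bulky silyl ether cannot take part in bromo-etherification of the neighbouring prenyl group.

Remark: HBr is removed across C4a–C8a before ring A is closed, because in a cis-fused cycloadduct the bromine on C4a and the hydrogen on C8a would be syn, and a bromine flanked by two carbonyl groups would behave as an electrophilic bromine donor.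

Assumption: the (S)-BINOL titanium catalyst directs attack to the Si face of the aldehyde, as in its allylation and aldol reactions; should the sense prove reversed, (R)-BINOL is used.

Step 1
Reactants: 1 5-bromovanillin (3-bromo-4-hydroxy-5-methoxybenzaldehyde)
Product: 2 3-bromo-5-methoxy-4-(triisopropylsilyloxy)benzaldehyde
Conditions: TIPSCl (1.2 equiv), imidazole (2.5 equiv), DMF, rt to 40 °C
Reagents that add atoms: triisopropylsilyl chloride (TIPSCl), CC(C)[Si](Cl)(C(C)C)C(C)C
Why: O-silylation of an acidic phenol with a silyl chloride and imidazole is routine even between two ortho substituents, and the triisopropylsilyl ether should tolerate aqueous phosphate, Lewis acids, NBS and DBU before buffered fluoride removes it.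

Step 2
Reactants: 2 3-bromo-5-methoxy-4-(triisopropylsilyloxy)benzaldehyde; 3 prenylboronic acid pinacol ester (4,4,5,5-tetramethyl-2-(3-methylbut-2-en-1-yl)-1,3,2-dioxaborolane)
Product: 4 3-methoxy-5-(3-methylbut-2-en-1-yl)-4-(triisopropylsilyloxy)benzaldehyde (ArCHO)
Conditions: 3 (1.5 equiv), PdCl2(IPent)(3-chloropyridine) (2 mol %; IPent = 1,3-bis[2,6-di(pentan-3-yl)phenyl]imidazol-2-ylidene), K3PO4 (3 equiv), THF/H2O, 60 °C
Reagents that add atoms: none
Why: Suzuki-Miyaura coupling of an aryl bromide with an allylic boronate, in which the very bulky carbene ligand makes reductive elimination occur at the unsubstituted allyl terminus, so that the linear prenyl group and not the 1,1-dimethylallyl isomer should be attached.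

Step 3
Reactants: 4 ArCHO; 5 (E)-1-methoxy-3-(trimethylsilyloxy)buta-1,3-diene
Product: 7 (2S)-2-Ar-2,3-dihydro-4H-pyran-4-one, via Mukaiyama aldol adduct 6 (not isolated)
Conditions: (S)-BINOL (20 mol %), Ti(OiPr)4 (10 mol %), CF3CO2H (cat.), 4 Å MS, Et2O, −20 °C; then CF3CO2H, CH2Cl2, 0 °C
Reagents that add atoms: none
Why: Catalytic asymmetric hetero-Diels-Alder reaction in its Mukaiyama aldol and cyclisation form, in which the (S)-BINOL titanium complex leaves the Si face of the aldehyde open to the diene terminus and so sets C2 as S, and acid then closes ring C by oxa-Michael addition with loss of methanol.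

Step 4
Reactants: 7 (2S)-2-Ar-2,3-dihydro-4H-pyran-4-one
Product: 8 (2S)-5-bromo-2-Ar-2,3-dihydro-4H-pyran-4-one
Conditions: NBS (1.05 equiv), CH2Cl2, −20 to 0 °C, dark
Reagents that add atoms: N-bromosuccinimide (NBS), O=C1CCC(=O)N1Br
Why: Electrophilic alpha-bromination of a vinylogous ester (bromine adds to the enol ether carbon C5 and the oxocarbenium ion loses H+), an irreversible substitution that should outrun the reversible bromonium formation at the prenyl alkene in an aprotic medium, where the bulky silyl ether cannot act as internal nucleophile.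

Step 5
Reactants: 9 methyl acetoacetate
Product: 10 methyl 3-(trimethylsilyloxy)but-2-enoate
Conditions: Me3SiCl, Et3N, hexane, rt
Reagents that add atoms: chlorotrimethylsilane, C[Si](C)(C)Cl
Why: O-silylation of the enol of a beta-keto ester with a silyl chloride and an amine is the standard first stage of bis(silyloxy)diene synthesis.

Step 6
Reactants: 10 methyl 3-(trimethylsilyloxy)but-2-enoate
Product: 12 1-methoxy-1,3-bis(trimethylsilyloxy)buta-1,3-diene, via lithium dienolate 11 (not isolated)
Conditions: LiN(iPr)2, THF, −78 °C; then Me3SiCl, −78 °C to rt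
Reagents that add atoms: chlorotrimethylsilane, C[Si](C)(C)Cl
Why: Deprotonation at the gamma-methyl group gives a dienolate that is silylated on oxygen, the established route to 1,3-bis(silyloxy)buta-1,3-dienes.

Step 7
Reactants: 8 (2S)-5-bromo-2-Ar-2,3-dihydro-4H-pyran-4-one; 12 1-methoxy-1,3-bis(trimethylsilyloxy)buta-1,3-diene
Product: 16 (2S)-5,7-dihydroxy-2-Ar-2,3-dihydro-4H-chromen-4-one, via bis-silyl Michael adduct 13 (not isolated), via bromo ketone keto ester 14 (not isolated), via dihydropyranone keto ester 15 (not isolated)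
Conditions: 12 (2.5 equiv), Me3SiOTf (0.3 equiv), CH2Cl2, −78 to −40 °C; 1 M HCl/THF, 0 °C; crude, DBU (4 equiv), MeCN, 0 °C to rt; 1 M HCl
Reagents that add atoms: none
Why: Proposed new method: Me3SiOTf silylates the C4 carbonyl of 8, so that C8a becomes an oxocarbenium carbon, and the unsubstituted CH2 terminus of 12, its most nucleophilic carbon, adds there in a Mukaiyama-Michael reaction (C8-C8a bond) to give 13, which dilute acid hydrolyses to bromo ketone 14. DBU then takes HBr out across C4a-C8a, as in the classical conversion of a 3-bromochroman-4-one into a chromone, at a stage where C4a still bears an enolisable hydrogen, so that no syn H/Br pair at a ring fusion and no bromine flanked by two carbonyl groups has to be handled, and the enone returns in 15. Deprotonation of 15 at C8 gives an extended enolate whose C4a attacks the ester carbon in a 6-(enolexo)-exo-trig Claisen condensation (C4a-C5 bond), and loss of methoxide followed by enolisation makes ring A aromatic. The closest known reaction types are the silyl-triflate-mediated addition of 1,3-bis(silyloxy)dienes to chromones, the cycloaddition-aromatisation of such dienes with halogenated quinones, and the base-induced Claisen cyclisation of 3,5,7-triketo esters to acylphloroglucinols. No stereocentre is created, since the C8a and C4a centres of 13 and 14 are destroyed again, and C2 is untouched because its C-O bond is never broken. The selectivity needed is regiochemical (CH2 terminus to C8a, ester carbon to C4a) and is secured by the matched polarity of the two partners, while the alternative aldol closure onto C4 would put the C4a=C8a double bond at a bridgehead.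

Step 8
Reactants: 16 (2S)-5,7-dihydroxy-2-Ar-2,3-dihydro-4H-chromen-4-one
Product: 17 (2S)-5,7-dihydroxy-2-[4-hydroxy-3-methoxy-5-(3-methylbut-2-en-1-yl)phenyl]-2,3-dihydro-4H-chromen-4-one (target)
Conditions: Bu4NF (1.2 equiv), AcOH (1.5 equiv), THF, 0 °C
Reagents that add atoms: none
Why: Fluoride-induced cleavage of an aryl silyl ether, buffered with acetic acid so that no C3 enolate (retro-oxa-Michael racemisation at C2) should form and no strong acid reaches the prenyl group next to the freed phenol.

Compound list

1 | 5-bromovanillin (3-bromo-4-hydroxy-5-methoxybenzaldehyde) | COc1cc(C=O)cc(Br)c1O | starting material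
2 | 3-bromo-5-methoxy-4-(triisopropylsilyloxy)benzaldehyde | COc1cc(C=O)cc(Br)c1O[Si](C(C)C)(C(C)C)C(C)C | intermediate
3 | prenylboronic acid pinacol ester | CC(C)=CCB1OC(C)(C)C(C)(C)O1 | starting material
4 | 3-methoxy-5-(3-methylbut-2-en-1-yl)-4-(triisopropylsilyloxy)benzaldehyde | COc1cc(C=O)cc(CC=C(C)C)c1O[Si](C(C)C)(C(C)C)C(C)C | intermediate
5 | (E)-1-methoxy-3-(trimethylsilyloxy)buta-1,3-diene | CO/C=C/C(=C)O[Si](C)(C)C | starting material
6 | (1E,5S)-1-methoxy-5-Ar-5-(trimethylsilyloxy)pent-1-en-3-one (Mukaiyama aldol adduct, not isolated) | COc1cc([C@@H](O[Si](C)(C)C)CC(=O)/C=C/OC)cc(CC=C(C)C)c1O[Si](C(C)C)(C(C)C)C(C)C | intermediate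
7 | (2S)-2-Ar-2,3-dihydro-4H-pyran-4-one | COc1cc([C@@H]2CC(=O)C=CO2)cc(CC=C(C)C)c1O[Si](C(C)C)(C(C)C)C(C)C | intermediate
8 | (2S)-5-bromo-2-Ar-2,3-dihydro-4H-pyran-4-one (key-step precursor) | COc1cc([C@@H]2CC(=O)C(Br)=CO2)cc(CC=C(C)C)c1O[Si](C(C)C)(C(C)C)C(C)C | intermediate
9 | methyl acetoacetate | CC(=O)CC(=O)OC | starting material
10 | methyl 3-(trimethylsilyloxy)but-2-enoate (mixture of geometric isomers) | COC(=O)C=C(C)O[Si](C)(C)C | intermediate
11 | lithium 1-methoxy-3-(trimethylsilyloxy)buta-1,3-dien-1-olate (lithium dienolate, not isolated) | [Li]OC(OC)=CC(=C)O[Si](C)(C)C | intermediate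
12 | 1-methoxy-1,3-bis(trimethylsilyloxy)buta-1,3-diene | C=C(O[Si](C)(C)C)C=C(OC)O[Si](C)(C)C | intermediate
13 | methyl 4-[(6S)-3-bromo-6-Ar-4-(trimethylsilyloxy)-5,6-dihydro-2H-pyran-2-yl]-3-(trimethylsilyloxy)but-2-enoate (bis-silyl Michael adduct, not isolated; C8a centre and enoate geometry not defined) | COc1cc([C@@H]2CC(O[Si](C)(C)C)=C(Br)C(CC(O[Si](C)(C)C)=CC(=O)OC)O2)cc(CC=C(C)C)c1O[Si](C(C)C)(C(C)C)C(C)C | intermediate
14 | methyl 4-[(6S)-3-bromo-6-Ar-4-oxotetrahydro-2H-pyran-2-yl]-3-oxobutanoate (bromo ketone keto ester, not isolated; epimers at C4a and C8a) | COc1cc([C@@H]2CC(=O)C(Br)C(CC(=O)CC(=O)OC)O2)cc(CC=C(C)C)c1O[Si](C(C)C)(C(C)C)C(C)C | intermediate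
15 | methyl 4-[(2S)-2-Ar-4-oxo-3,4-dihydro-2H-pyran-6-yl]-3-oxobutanoate (dihydropyranone keto ester, not isolated) | COc1cc([C@@H]2CC(=O)C=C(CC(=O)CC(=O)OC)O2)cc(CC=C(C)C)c1O[Si](C(C)C)(C(C)C)C(C)C | intermediate
16 | (2S)-5,7-dihydroxy-2-[3-methoxy-5-(3-methylbut-2-en-1-yl)-4-(triisopropylsilyloxy)phenyl]-2,3-dihydro-4H-chromen-4-one (key-step product) | COc1cc([C@@H]2CC(=O)c3c(O)cc(O)cc3O2)cc(CC=C(C)C)c1O[Si](C(C)C)(C(C)C)C(C)C | intermediate
17 | (2S)-5,7-dihydroxy-2-[4-hydroxy-3-methoxy-5-(3-methylbut-2-en-1-yl)phenyl]-2,3-dihydro-4H-chromen-4-one | COc1cc([C@@H]2CC(=O)c3c(O)cc(O)cc3O2)cc(CC=C(C)C)c1O | target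

Total step count: 8 (six on the main line, two for diene 12).
Longest linear sequence: 6 steps (steps 1, 2, 3, 4, 7, 8; 1 → 2 → 4 → 7 → 8 → 16 → 17).

Steps most likely to fail

1. Step 7 (Proposed new method). Four processes may go wrong:
- Base may open ring C by beta-elimination of O1 from C8a, and the freed alkoxide may then displace the alpha-bromide (ring contraction) instead of HBr being lost across C4a–C8a.
- The Claisen closure may stall at the open keto ester stage.
- Reversible retro-oxa-Michael opening at C2 under DBU may erode the enantiomeric purity.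
- The silyl triflate may ionise the benzylic C2–O bond.

Fallback (known chemistry, ring A first), setting out from aldehyde 4 and coming back at 16: commercial methyl 2,4,6-trihydroxybenzoate is protected with MOMCl and iPr2NEt to methyl 2-hydroxy-4,6-bis(methoxymethoxy)benzoate F1. Crossed Claisen condensation of F1 with lithiated tert-butyl acetate (LiN(iPr)2, THF, −78 °C) gives tert-butyl 3-[2-hydroxy-4,6-bis(methoxymethoxy)phenyl]-3-oxopropanoate F2. Knoevenagel condensation of F2 with 4 (piperidine, AcOH, toluene, 4 Å MS) gives tert-butyl 2-[2-hydroxy-4,6-bis(methoxymethoxy)benzoyl]-3-Ar-prop-2-enoate F3. A cinchona-alkaloid-derived bifunctional thiourea (the quinine- or quinidine-based pseudoenantiomer that gives the 2S series, toluene, −25 °C) catalyses the intramolecular oxa-Michael addition to tert-butyl (2S)-2-Ar-5,7-bis(methoxymethoxy)-4-oxochromane-3-carboxylate F4. TsOH·H2O in toluene at 80 °C then cleaves the tert-butyl ester with decarboxylation and removes both MOM ethers, which should give 16.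

2. Step 4. The electrophilic bromine may attack the prenyl double bond or ring B in competition with C5, or a second bromination may follow.

Fallback (bromination of a silyl enol ether instead of the vinylogous ester), setting out from 4 and 5 and coming back at 8: a concerted cycloaddition catalysed by the chromium tetrafluoroborate complex (salen)CrBF4 (salen = dianion of N,N'-bis(3,5-di-tert-butylsalicylidene)cyclohexane-1,2-diamine, enantiomer chosen for Si-face attack) leaves the primary cycloadduct (6S)-2-methoxy-6-Ar-4-(trimethylsilyloxy)-5,6-dihydro-2H-pyran F5 intact. NBS at −78 °C brominates its silyl enol ether, which is far more nucleophilic than the prenyl alkene, to (6S)-3-bromo-2-methoxy-6-Ar-tetrahydropyran-4-one F6. CF3CO2H in CH2Cl2 at 0 °C then eliminates methanol to give 8.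

3. Step 3. Addition to the hindered, electron-rich aldehyde may be slow or poorly face-selective, and the acid used for ring closure may damage the prenyl group.

Fallback (hydrogen-bond catalysis with an amino silyloxy diene, no acid), setting out from 4 and coming back at 7: 4 reacts with 1-(dimethylamino)-3-(tert-butyldimethylsilyloxy)buta-1,3-diene under catalysis by α,α,α',α'-tetra(1-naphthyl)-2,2-dimethyl-1,3-dioxolane-4,5-dimethanol (enantiomer chosen for Si-face attack, toluene, −40 °C) to give (6S)-4-(tert-butyldimethylsilyloxy)-N,N-dimethyl-6-Ar-5,6-dihydro-2H-pyran-2-amine F7. Acetyl chloride (CH2Cl2, −78 °C) then removes the amino and silyl groups to give 7.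

Further compounds

F1 | step 7 | methyl 2-hydroxy-4,6-bis(methoxymethoxy)benzoate | COC(=O)c1c(O)cc(OCOC)cc1OCOC
F2 | step 7 | tert-butyl 3-[2-hydroxy-4,6-bis(methoxymethoxy)phenyl]-3-oxopropanoate | CC(C)(C)OC(=O)CC(=O)c1c(O)cc(OCOC)cc1OCOC
F3 | step 7 | tert-butyl 2-[2-hydroxy-4,6-bis(methoxymethoxy)benzoyl]-3-Ar-prop-2-enoate (E/Z mixture) | CC(C)(C)OC(=O)C(=Cc1cc(OC)c(O[Si](C(C)C)(C(C)C)C(C)C)c(CC=C(C)C)c1)C(=O)c1c(O)cc(OCOC)cc1OCOC
F4 | step 7 | tert-butyl (2S)-2-Ar-5,7-bis(methoxymethoxy)-4-oxochromane-3-carboxylate (C3 epimers) | COc1cc([C@@H]2C(C(=O)OC(C)(C)C)C(=O)c3c(OCOC)cc(OCOC)cc3O2)cc(CC=C(C)C)c1O[Si](C(C)C)(C(C)C)C(C)C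
F5 | step 4 | (6S)-2-methoxy-6-Ar-4-(trimethylsilyloxy)-5,6-dihydro-2H-pyran | COc1cc([C@@H]2CC(O[Si](C)(C)C)=CC(OC)O2)cc(CC=C(C)C)c1O[Si](C(C)C)(C(C)C)C(C)C
F6 | step 4 | (6S)-3-bromo-2-methoxy-6-Ar-tetrahydropyran-4-one | COc1cc([C@@H]2CC(=O)C(Br)C(OC)O2)cc(CC=C(C)C)c1O[Si](C(C)C)(C(C)C)C(C)C
F7 | step 3 | (6S)-4-(tert-butyldimethylsilyloxy)-N,N-dimethyl-6-Ar-5,6-dihydro-2H-pyran-2-amine | COc1cc([C@@H]2CC(O[Si](C)(C)C(C)(C)C)=CC(N(C)C)O2)cc(CC=C(C)C)c1O[Si](C(C)C)(C(C)C)C(C)C
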